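**Retrosynthetic overview**
- The target comes from its penta-O-benzyl ether by hydrogenolysis; the single methyl ether is carried through from 4-methoxybenzaldehyde.
- Both pyranone rings (the two O1–C2 bonds) are closed last and together, by a twofold oxidative oxa-cyclisation of a bis(2'-hydroxychalcone).
- The bis-chalcone comes from a biaryl aldehyde-chalcone and a 2-hydroxy-4,6-bis(benzyloxy)acetophenone (Claisen–Schmidt); the biaryl bond is made earlier by Suzuki–Miyaura coupling on simple arenes.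
- The iodochalcone partner comes from phloroacetophenone by benzylation, iodination ortho to the one free chelated phenol, and condensation with 4-methoxybenzaldehyde; that free phenol next to the biaryl bond fixes the 8-linkage.

Assumption: the target has no stereocentre and the SMILES fixes no axial configuration, so no stereocontrol is needed; 4-(benzyloxy)-3-bromobenzaldehyde is taken as a catalogue building block.

**Step 1**
Reactants: 1 2,4,6-trihydroxyacetophenone; 2 benzyl bromide
Product: 3 1-[2,4-bis(benzyloxy)-6-hydroxyphenyl]ethan-1-one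
Conditions: BnBr (2.1 equiv), K2CO3 (2.2 equiv), DMF, 0 °C → rt, 16 h
Reagents that add atoms: benzyl bromide (compound 2), BrCc1ccccc1
Why: Williamson ether synthesis in which the para-hydroxyl and one of the two equivalent ortho-hydroxyls are benzylated while the last ortho-hydroxyl is held back by its hydrogen bond to the acetyl carbonyl, leaving free exactly the phenol that later becomes O1.

**Step 2**
Reactants: 3 1-[2,4-bis(benzyloxy)-6-hydroxyphenyl]ethan-1-one; 4 N-iodosuccinimide
Product: 5 1-[4,6-bis(benzyloxy)-2-hydroxy-3-iodophenyl]ethan-1-one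
Conditions: NIS (1.05 equiv), CF3CO2H (10 mol %), MeCN/CH2Cl2, 0 °C → rt, dark
Reagents that add atoms: N-iodosuccinimide (compound 4), O=C1CCC(=O)N1I
Why: Electrophilic aromatic iodination (SEAr) is expected at C3, ortho to the free phenol, because the other activated position (C5) lies between two bulky benzyloxy groups.

**Step 3**
Reactants: 5 1-[4,6-bis(benzyloxy)-2-hydroxy-3-iodophenyl]ethan-1-one; 6 4-methoxybenzaldehyde
Product: 7 (2E)-1-[4,6-bis(benzyloxy)-2-hydroxy-3-iodophenyl]-3-(4-methoxyphenyl)prop-2-en-1-one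
Conditions: 6 (1.5 equiv), 50% aq KOH, EtOH/THF, rt, 36 h; then cold 1 M HCl
Reagents that add atoms: none
Why: Claisen–Schmidt aldol condensation of the methyl ketone with a non-enolisable aldehyde gives the E-enone by E1cB dehydration, and the aryl iodide is inert to aqueous KOH at room temperature.

**Step 4**
Reactants: 8 4-(benzyloxy)-3-bromobenzaldehyde; 9 bis(pinacolato)diboron; 7 (2E)-1-[4,6-bis(benzyloxy)-2-hydroxy-3-iodophenyl]-3-(4-methoxyphenyl)prop-2-en-1-one
Product: 11 4-(benzyloxy)-3-{4,6-bis(benzyloxy)-2-hydroxy-3-[(2E)-3-(4-methoxyphenyl)prop-2-enoyl]phenyl}benzaldehyde, via aryl pinacol boronate 10 (not isolated)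
Conditions: 8 (1.3 equiv), B2pin2 (1.35 equiv), Pd(OAc)2 (4 mol %), XPhos (8 mol %), KOAc (3 equiv), 1,4-dioxane, 90 °C, 2 h; then 7 (1.0 equiv), aq K3PO4 (3 equiv), 85 °C, 8 h
Reagents that add atoms: none
Why: Miyaura borylation of the aryl bromide is followed in the same flask by Suzuki–Miyaura coupling with the aryl iodide, the bulky electron-rich XPhos ligand being chosen for the tri-ortho-substituted biaryl, and the aldehyde, enone and free phenol tolerate KOAc and K3PO4.

**Step 5**
Reactants: 11 4-(benzyloxy)-3-{4,6-bis(benzyloxy)-2-hydroxy-3-[(2E)-3-(4-methoxyphenyl)prop-2-enoyl]phenyl}benzaldehyde; 3 1-[2,4-bis(benzyloxy)-6-hydroxyphenyl]ethan-1-one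
Product: 12 (2E)-1-[2,4-bis(benzyloxy)-6-hydroxyphenyl]-3-[4-(benzyloxy)-3-{4,6-bis(benzyloxy)-2-hydroxy-3-[(2E)-3-(4-methoxyphenyl)prop-2-enoyl]phenyl}phenyl]prop-2-en-1-one
Conditions: 3 (1.2 equiv), 50% aq KOH, EtOH/THF, rt, 48 h; then cold 1 M HCl
Reagents that add atoms: none
Why: Second Claisen–Schmidt condensation, in which 11 has no methyl ketone left and can only act as the aldehyde partner, so self-condensation is excluded, and the strongly basic medium returns any flavanone formed in step 4 to the open chalcone.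

**Step 6**
Reactants: 12 the bis(2'-hydroxychalcone) from step 5
Product: 14 5,7-bis(benzyloxy)-8-{2-(benzyloxy)-5-[5,7-bis(benzyloxy)-4-oxo-4H-chromen-2-yl]phenyl}-2-(4-methoxyphenyl)-4H-chromen-4-one, via flavone-chalcone 13 (not isolated)
Conditions: Pd(O2CCF3)2 (10 mol %), 4,5-diazafluoren-9-one (10 mol %), O2 (1 atm), DMSO, 80 °C, 24 h
Reagents that add atoms: none
Why: Proposed new method: a twofold aerobic dehydrogenative oxa-annulation in which each chelated phenol binds divalent palladium as a phenoxide and adds 6-endo to the β-carbon of its enone (oxa-Michael-type oxypalladation forming the O1–C2 bond and a C3-bound palladium enolate), β-hydride elimination of the C2–H gives the pyranone, and O2 returns zerovalent palladium to the divalent state with water as the only by-product, while any flavanone formed by protonation re-enters through α-palladation and the unhindered apigenin-unit phenol is expected to close first (13); the closest known reaction types are the aerobic palladium-catalysed α,β-dehydrogenation of chromanones and flavanones and the Wacker-type oxidative cyclisation of single 2'-hydroxychalcones, which have not been shown to close two pyranone rings at once on a biaryl bis-chalcone.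

**Step 7**
Reactants: 14 the penta-O-benzyl biflavone from step 6
Product: 15 podocarpusflavone A, 8-[5-(5,7-dihydroxy-4-oxo-4H-chromen-2-yl)-2-hydroxyphenyl]-5,7-dihydroxy-2-(4-methoxyphenyl)-4H-chromen-4-one
Conditions: H2 (1 atm), Pd/C (10 wt %), THF/MeOH 1:1, rt
Reagents that add atoms: none
Why: Catalytic hydrogenolysis cleaves the five aryl benzyl ethers, the aryl methyl ether is inert, and the pyranone C2=C3 bonds (vinylogous esters) are reduced much more slowly than O-benzyl groups are cleaved.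

**Compound list**
1 | 2,4,6-trihydroxyacetophenone | CC(=O)c1c(O)cc(O)cc1O | starting material
2 | benzyl bromide | BrCc1ccccc1 | starting material
3 | 1-[2,4-bis(benzyloxy)-6-hydroxyphenyl]ethan-1-one | CC(=O)c1c(O)cc(OCc2ccccc2)cc1OCc1ccccc1 | intermediate
4 | N-iodosuccinimide | O=C1CCC(=O)N1I | starting material
5 | 1-[4,6-bis(benzyloxy)-2-hydroxy-3-iodophenyl]ethan-1-one | CC(=O)c1c(O)c(I)c(OCc2ccccc2)cc1OCc1ccccc1 | intermediate
6 | 4-methoxybenzaldehyde | COc1ccc(C=O)cc1 | starting material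
7 | (2E)-1-[4,6-bis(benzyloxy)-2-hydroxy-3-iodophenyl]-3-(4-methoxyphenyl)prop-2-en-1-one | COc1ccc(/C=C/C(=O)c2c(O)c(I)c(OCc3ccccc3)cc2OCc2ccccc2)cc1 | intermediate
8 | 4-(benzyloxy)-3-bromobenzaldehyde | O=Cc1ccc(OCc2ccccc2)c(Br)c1 | starting material
9 | bis(pinacolato)diboron | CC1(C)OB(OC1(C)C)B1OC(C)(C)C(C)(C)O1 | starting material
10 | 4-(benzyloxy)-3-(4,4,5,5-tetramethyl-1,3,2-dioxaborolan-2-yl)benzaldehyde | O=Cc1ccc(OCc2ccccc2)c(B2OC(C)(C)C(C)(C)O2)c1 | intermediate
11 | 4-(benzyloxy)-3-{4,6-bis(benzyloxy)-2-hydroxy-3-[(2E)-3-(4-methoxyphenyl)prop-2-enoyl]phenyl}benzaldehyde | COc1ccc(/C=C/C(=O)c2c(O)c(-c3cc(C=O)ccc3OCc3ccccc3)c(OCc3ccccc3)cc2OCc2ccccc2)cc1 | intermediate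
12 | (2E)-1-[2,4-bis(benzyloxy)-6-hydroxyphenyl]-3-[4-(benzyloxy)-3-{4,6-bis(benzyloxy)-2-hydroxy-3-[(2E)-3-(4-methoxyphenyl)prop-2-enoyl]phenyl}phenyl]prop-2-en-1-one | COc1ccc(/C=C/C(=O)c2c(O)c(-c3cc(/C=C/C(=O)c4c(O)cc(OCc5ccccc5)cc4OCc4ccccc4)ccc3OCc3ccccc3)c(OCc3ccccc3)cc2OCc2ccccc2)cc1 | intermediate
13 | 5,7-bis(benzyloxy)-2-[4-(benzyloxy)-3-{4,6-bis(benzyloxy)-2-hydroxy-3-[(2E)-3-(4-methoxyphenyl)prop-2-enoyl]phenyl}phenyl]-4H-chromen-4-one | COc1ccc(/C=C/C(=O)c2c(O)c(-c3cc(-c4cc(=O)c5c(OCc6ccccc6)cc(OCc6ccccc6)cc5o4)ccc3OCc3ccccc3)c(OCc3ccccc3)cc2OCc2ccccc2)cc1 | intermediate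
14 | 5,7-bis(benzyloxy)-8-{2-(benzyloxy)-5-[5,7-bis(benzyloxy)-4-oxo-4H-chromen-2-yl]phenyl}-2-(4-methoxyphenyl)-4H-chromen-4-one | COc1ccc(-c2cc(=O)c3c(OCc4ccccc4)cc(OCc4ccccc4)c(-c4cc(-c5cc(=O)c6c(OCc7ccccc7)cc(OCc7ccccc7)cc6o5)ccc4OCc4ccccc4)c3o2)cc1 | intermediate
15 | podocarpusflavone A | COc1ccc(-c2cc(=O)c3c(O)cc(O)c(-c4cc(-c5cc(=O)c6c(O)cc(O)cc6o5)ccc4O)c3o2)cc1 | target

**Step count and risks**
Total steps: 7. Longest linear sequence: 7 (steps 1 to 7; ketone 3 is used again in step 5 and aldehyde 8 is bought).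

The three steps most likely to fail:

Step 6 (the new twofold aerobic cyclisation). It may stall at the half-closed 13 because the second phenol is flanked by the biaryl, or palladium may attack the electron-rich rings. The fallback uses known chemistry, closes the rings one at a time, sets out from 11 and comes back at 14. Aldehyde-chalcone 11 is cyclised with I2 (10 mol %) in DMSO at 130 °C, the classical iodine-mediated oxidative cyclisation of a 2'-hydroxychalcone, to 4-(benzyloxy)-3-[5,7-bis(benzyloxy)-2-(4-methoxyphenyl)-4-oxo-4H-chromen-8-yl]benzaldehyde F5. Claisen–Schmidt condensation of F5 with ketone 3 (aq KOH, EtOH/THF, rt) gives 5,7-bis(benzyloxy)-8-{2-(benzyloxy)-5-[(1E)-3-[2,4-bis(benzyloxy)-6-hydroxyphenyl]-3-oxoprop-1-en-1-yl]phenyl}-2-(4-methoxyphenyl)-4H-chromen-4-one F6. A second I2/DMSO cyclisation of F6 gives 14.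

Step 4 (one-pot borylation and hindered coupling on a base-sensitive iodochalcone). Protodeiodination, flavanone formation or slow coupling at the doubly ortho-substituted iodide may lower the yield. The fallback moves the coupling to the ketone stage with the aldehyde masked; it sets out from 8 and 5 and comes back at 11. Aldehyde 8 is protected with ethylene glycol (TsOH, toluene, Dean–Stark) as 2-[4-(benzyloxy)-3-bromophenyl]-1,3-dioxolane F1. Miyaura borylation (B2pin2, Pd(dppf)Cl2, KOAc, dioxane, 90 °C) gives the isolated 2-[2-(benzyloxy)-5-(1,3-dioxolan-2-yl)phenyl]-4,4,5,5-tetramethyl-1,3,2-dioxaborolane F2. Suzuki–Miyaura coupling of F2 with iodoketone 5 (Pd(OAc)2, SPhos, K3PO4, toluene/H2O, 90 °C), with no enone present, gives 1-{4,6-bis(benzyloxy)-3-[2-(benzyloxy)-5-(1,3-dioxolan-2-yl)phenyl]-2-hydroxyphenyl}ethan-1-one F3. Claisen–Schmidt condensation with 6 gives (2E)-1-{4,6-bis(benzyloxy)-3-[2-(benzyloxy)-5-(1,3-dioxolan-2-yl)phenyl]-2-hydroxyphenyl}-3-(4-methoxyphenyl)prop-2-en-1-one F4, and 1 M HCl in THF at rt unmasks the aldehyde to give 11.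

Step 7 (fivefold hydrogenolysis). Poor solubility of the partly debenzylated intermediates or slow over-reduction of a C2=C3 bond may interfere. The fallback replaces hydrogenolysis with Lewis-acid dealkylation; it sets out from 14 and comes back at 15. BCl3 (10 equiv) with pentamethylbenzene (15 equiv) as benzyl-cation scavenger in CH2Cl2 at −78 °C → 0 °C cleaves the benzyl ethers, the chelated ones first, and leaves the unchelated 4-methoxyphenyl ether intact. This fallback makes no new compound (entry F0).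

**Further compounds**
F1 | step 4 | 2-[4-(benzyloxy)-3-bromophenyl]-1,3-dioxolane | Brc1cc(C2OCCO2)ccc1OCc1ccccc1
F2 | step 4 | 2-[2-(benzyloxy)-5-(1,3-dioxolan-2-yl)phenyl]-4,4,5,5-tetramethyl-1,3,2-dioxaborolane | CC1(C)OB(OC1(C)C)c1cc(C2OCCO2)ccc1OCc1ccccc1
F3 | step 4 | 1-{4,6-bis(benzyloxy)-3-[2-(benzyloxy)-5-(1,3-dioxolan-2-yl)phenyl]-2-hydroxyphenyl}ethan-1-one | CC(=O)c1c(O)c(-c2cc(C3OCCO3)ccc2OCc2ccccc2)c(OCc2ccccc2)cc1OCc1ccccc1
F4 | step 4 | (2E)-1-{4,6-bis(benzyloxy)-3-[2-(benzyloxy)-5-(1,3-dioxolan-2-yl)phenyl]-2-hydroxyphenyl}-3-(4-methoxyphenyl)prop-2-en-1-one | COc1ccc(/C=C/C(=O)c2c(O)c(-c3cc(C4OCCO4)ccc3OCc3ccccc3)c(OCc3ccccc3)cc2OCc2ccccc2)cc1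
F5 | step 6 | 4-(benzyloxy)-3-[5,7-bis(benzyloxy)-2-(4-methoxyphenyl)-4-oxo-4H-chromen-8-yl]benzaldehyde | COc1ccc(-c2cc(=O)c3c(OCc4ccccc4)cc(OCc4ccccc4)c(-c4cc(C=O)ccc4OCc4ccccc4)c3o2)cc1
F6 | step 6 | 5,7-bis(benzyloxy)-8-{2-(benzyloxy)-5-[(1E)-3-[2,4-bis(benzyloxy)-6-hydroxyphenyl]-3-oxoprop-1-en-1-yl]phenyl}-2-(4-methoxyphenyl)-4H-chromen-4-one | COc1ccc(-c2cc(=O)c3c(OCc4ccccc4)cc(OCc4ccccc4)c(-c4cc(/C=C/C(=O)c5c(O)cc(OCc6ccccc6)cc5OCc5ccccc5)ccc4OCc4ccccc4)c3o2)cc1
F0 | step 7 | none | none
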